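**Assumption:** atoms carry germacrane numbers (C1–C15); the SMILES is read as 1R,6R,8S with a 4Z olefin (C3 and C6 cis on C4=C5).

## Retrosynthetic overview

1. Target ⇐ diol 20 (selective 13‑O‑acetylation) ⇐ ten‑membered 2‑silyloxyfuran enone 18 (CBS reduction at C1, protodesilylation sets C6).
2. 18 ⇐ tricyclic tertiary alcohol 15 by cleaving the C1–C6 bond: cyclohexene ring A opens into the ten‑membered ring (four‑carbon ring expansion), and its cis olefin becomes 4Z.
3. 15 ⇐ spiro α‑keto butenolide 14 by intramolecular Ni/Cr alkenylation (C1–C10 bond, temporary ring B).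
4. 14 ⇐ aldehyde 10 + 2,3‑dibromopropene (asymmetric 2‑bromoallylation sets C8); 10 ⇐ allenoate 7 (iodolactonisation, formylation) ⇐ 3‑methylcyclohexenone + propargyl alcohol + 2 CO.
5. Ring order: ring A (bought) → spiro butenolide → ring B → ten‑membered ring by expansion.

## Route

Step 1
Reactants: 1 3‑methylcyclohex‑2‑en‑1‑one
Product: 2 (±)‑6‑hydroxy‑3‑methylcyclohex‑2‑en‑1‑one
Conditions: NaN(SiMe3)2, THF, −78 °C; trans‑2‑(phenylsulfonyl)‑3‑phenyloxaziridine, −78 °C; AcOH quench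
Reagents that add atoms: trans‑2‑(phenylsulfonyl)‑3‑phenyloxaziridine O=S(=O)(N1OC1c1ccccc1)c1ccccc1
Why: Kinetic α′‑deprotonation gives the cross‑conjugated enolate, which is hydroxylated by the N‑sulfonyloxaziridine (Davis oxidation); the racemic carbinol (future C1) is oxidised later, so its configuration is irrelevant.

Step 2
Reactants: 3 prop‑2‑yn‑1‑ol
Product: 4 tert‑butyldimethyl(prop‑2‑yn‑1‑yloxy)silane
Conditions: TBSCl, imidazole, CH2Cl2, 0 °C → rt
Reagents that add atoms: tert‑butyldimethylsilyl chloride CC(C)(C)[Si](C)(C)Cl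
Why: Standard silylation; the future C13 oxygen is carried as a silyl ether, which is not a leaving group when the furanolate is generated in step 11.

Step 3
Reactants: 2 (±)‑6‑hydroxy‑3‑methylcyclohex‑2‑en‑1‑one; 4 tert‑butyldimethyl(prop‑2‑yn‑1‑yloxy)silane
Product: 6 3a‑{3‑[(tert‑butyldimethylsilyl)oxy]prop‑1‑yn‑1‑yl}‑5‑methyl‑3a,6,7,7a‑tetrahydro‑1,3‑benzodioxol‑2‑one, via dilithium diolate 5 (not isolated)
Conditions: 4 (2.2 equiv), n‑BuLi (2.2 equiv), THF, −78 °C; add 2, −78 → 0 °C; then 1,1′‑carbonyldiimidazole, rt; AcOH quench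
Reagents that add atoms: 1,1′‑carbonyldiimidazole O=C(n1ccnc1)n1ccnc1
Why: Lithium acetylide adds 1,2 to the enone carbonyl (the first equivalent deprotonates the hydroxyl), and the 1,2‑dialkoxide is closed by CDI to a cyclic carbonate that is both propargylic leaving group and mask for the C1 hydroxyl; the stereocentres formed are erased later.

Step 4
Reactants: 6 cyclic carbonate
Product: 7 methyl 2‑{[(tert‑butyldimethylsilyl)oxy]methyl}‑3‑(6‑hydroxy‑3‑methylcyclohex‑2‑en‑1‑ylidene)prop‑2‑enoate (vinylallenoate)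
Conditions: Pd2(dba)3·CHCl3 (2.5 mol %), PPh3 (10 mol %), CO (1–5 atm), MeOH, 45 °C
Reagents that add atoms: carbon monoxide [C-]#[O+]; methanol CO
Why: Tsuji decarboxylative carbonylation of a propargylic carbonate: zerovalent palladium opens the tertiary C6–O bond in SN2′ fashion to an allenylpalladium alkoxide, and CO insertion with methanolysis gives the 2,3‑dienoate (C12 installed) and frees the C1 hydroxyl.

Step 5
Reactants: 7 vinylallenoate
Product: 8 10‑hydroxy‑4‑iodo‑7‑methyl‑3‑{[(tert‑butyldimethylsilyl)oxy]methyl}‑1‑oxaspiro[4.5]deca‑3,6‑dien‑2‑one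
Conditions: I2 (2 equiv), MeCN, rt, dark; Na2S2O3 wash
Reagents that add atoms: iodine II
Why: Iodolactonisation of a 2,3‑allenoate: iodonium attack at the central allene carbon and five‑ring closure by the ester carbonyl oxygen at the allene terminus (methyl lost as MeI) form the spiro C6–O bond and leave a C7 iodide.

Step 6
Reactants: 8 spiro iodobutenolide alcohol
Product: 9 4‑iodo‑7‑methyl‑3‑{[(tert‑butyldimethylsilyl)oxy]methyl}‑1‑oxaspiro[4.5]deca‑3,6‑diene‑2,10‑dione
Conditions: Dess–Martin periodinane, CH2Cl2, rt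
Reagents that add atoms: none
Why: Dess–Martin oxidation of the only free hydroxyl gives the C1 ketone; quaternary C6 prevents the β,γ‑olefin from moving into conjugation.

Step 7
Reactants: 9 spiro iodobutenolide ketone
Product: 10 7‑methyl‑2,10‑dioxo‑3‑{[(tert‑butyldimethylsilyl)oxy]methyl}‑1‑oxaspiro[4.5]deca‑3,6‑diene‑4‑carbaldehyde
Conditions: Pd(PPh3)4 (5 mol %), CO (3 atm), Bu3SnH (slow addition), THF, 50 °C
Reagents that add atoms: carbon monoxide [C-]#[O+]
Why: Stille‑type reductive carbonylation (formylation) of the vinyl iodide installs C8; oxidative addition at C–I is much faster than ionisation of the hindered allylic lactone.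

Step 8
Reactants: 10 spiro butenolide keto‑aldehyde; 11 2,3‑dibromoprop‑1‑ene
Product: 13 4‑[(1S)‑3‑bromo‑1‑hydroxybut‑3‑en‑1‑yl]‑7‑methyl‑3‑{[(tert‑butyldimethylsilyl)oxy]methyl}‑1‑oxaspiro[4.5]deca‑3,6‑diene‑2,10‑dione, via trimethylsilyl ether 12 (not isolated)
Conditions: CrBr3 (10 mol %), chiral oxazoline–sulfonamide ligand (Kishi type, si‑face‑selective enantiomer, 12 mol %), Et3N (20 mol %), Mn powder, cobalt phthalocyanine (1 mol %), TMSCl, LiCl, THF, 0 °C; aq. citric acid/THF work‑up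
Reagents that add atoms: none
Why: Catalytic asymmetric Nozaki–Hiyama 2‑haloallylation: the cobalt/chromium relay turns the allylic bromide into a 2‑bromoallylchromium that adds to the aldehyde rather than the hindered ketone, and ligand‑controlled si‑face attack sets 8S (the facial sense of the chosen ligand enantiomer must be confirmed on a model); the vinylic bromide is untouched and the two spiro epimers are carried on together.

Step 9
Reactants: 13 (S)‑homoallylic alcohol
Product: 14 (1S)‑3‑bromo‑1‑[7‑methyl‑2,10‑dioxo‑3‑{[(tert‑butyldimethylsilyl)oxy]methyl}‑1‑oxaspiro[4.5]deca‑3,6‑dien‑4‑yl]but‑3‑en‑1‑yl acetate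
Conditions: Ac2O, pyridine, DMAP (cat.), CH2Cl2, 0 °C
Reagents that add atoms: acetic anhydride CC(=O)OC(C)=O
Why: Acetylation installs the final C8 ester and prevents hemiketal formation with the C1 ketone; C8 is not affected.

Step 10
Reactants: 14 spiro keto vinyl bromide
Product: 15 (8S)‑8‑acetoxy‑1‑hydroxy‑13‑(tert‑butyldimethylsilyloxy)‑1,6‑cyclogermacra‑4,7(11),10(14)‑trien‑6,12‑olide
Conditions: CrCl2 (6 equiv), NiCl2 (5 mol %), DMSO, 25 → 40 °C, 0.01 M
Reagents that add atoms: none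
Why: Intramolecular Nozaki–Hiyama–Kishi alkenylation: nickel activates the vinyl bromide, the alkenylchromium adds to the α‑acyloxy‑activated C1 ketone to close six‑membered ring B (esters and lactone are inert); the new C1 centre and C6 are both erased in step 11, so all diastereomers are used.

Step 11
Reactants: 15 tricyclic tertiary alcohol
Product: 18 (4Z,8S)‑8‑acetoxy‑12,13‑bis(tert‑butyldimethylsilyloxy)‑6,12‑epoxygermacra‑4,6,10(14),11‑tetraen‑1‑one, via potassium alkoxide 16 (not isolated), via potassium furanolate 17 (not isolated)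
Conditions: TBSCl (2.5 equiv), KN(SiMe3)2 (1.1 equiv), THF–DMPU (9:1), −78 → −40 °C; pH 7 buffer
Reagents that add atoms: tert‑butyldimethylsilyl chloride CC(C)(C)[Si](C)(C)Cl
Why: Proposed new method: the tertiary potassium alkoxide 16 undergoes a retro‑vinylogous‑aldol (Grob‑type) cleavage of C1–C6 because the carbanion released at C6 is an aromatic 2‑oxidofuran (far less basic than the alkoxide) and two adjacent fully substituted carbons are relieved, so ring A expands by four carbons to the ten‑membered enone with the cyclohexene cis olefin carried over as 4Z; TBSCl present in the flask O‑silylates furanolate 17 before it can re‑add to C1 or add transannularly to the new enone, and the C13 silyl ether cannot be eliminated from the furanolate; the closest known reaction types are Trost's condensative ring expansion of α‑sulfonyl ketones and anionic retro‑aldol fragmentations, whereas a vinylogous version with a furanolate leaving group that makes a ten‑membered carbocycle has not been shown; C8 is untouched.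

Step 12
Reactants: 18 ten‑membered silyloxyfuran enone
Product: 20 (1R,4Z,6R,8S)‑8‑acetoxy‑1,13‑dihydroxygermacra‑4,7(11),10(14)‑trien‑6,12‑olide, via silyloxyfuran alcohol 19 (not isolated)
Conditions: (S)‑Me‑CBS (0.3 equiv), catecholborane, toluene, −78 °C; then HF·pyridine, THF, 0 °C; then Et3N (0.3 equiv), CH2Cl2, rt
Reagents that add atoms: none
Why: Corey–Bakshi–Shibata reduction with the 2‑methylene alkenyl group as the large substituent gives 1R by reagent control; fluoride then removes both silyl groups, the silyloxyfuran is protonated, and amine equilibration through the furanolate (no enone and no C13 leaving group present) gives the conjugated butenolide, with the 6R epimer hoped for but not secured (see risks).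

Step 13
Reactants: 20 diol
Product: 21 8α,13‑diacetoxy‑1β‑hydroxygermacra‑4,7(11),10(14)‑trien‑6α,12‑olide
Conditions: AcCl (1.05 equiv), 2,4,6‑collidine, CH2Cl2, −78 °C
Reagents that add atoms: acetyl chloride CC(Cl)=O
Why: Selective acylation of the primary allylic C13 hydroxyl over the secondary C1 hydroxyl with a hindered base at low temperature, which does not epimerise C6.

## Compound list

1 | 3‑methylcyclohex‑2‑en‑1‑one | CC1=CC(=O)CCC1 | starting material
2 | (±)‑6‑hydroxy‑3‑methylcyclohex‑2‑en‑1‑one | CC1=CC(=O)C(O)CC1 | intermediate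
3 | prop‑2‑yn‑1‑ol | C#CCO | starting material
4 | tert‑butyldimethyl(prop‑2‑yn‑1‑yloxy)silane | C#CCO[Si](C)(C)C(C)(C)C | intermediate
5 | dilithium diolate of 1‑{3‑[(tert‑butyldimethylsilyl)oxy]prop‑1‑yn‑1‑yl}‑3‑methylcyclohex‑2‑ene‑1,6‑diol (racemic, cis/trans) | CC1=CC([O-])(C#CCO[Si](C)(C)C(C)(C)C)C([O-])CC1.[Li+].[Li+] | intermediate
6 | 3a‑{3‑[(tert‑butyldimethylsilyl)oxy]prop‑1‑yn‑1‑yl}‑5‑methyl‑3a,6,7,7a‑tetrahydro‑1,3‑benzodioxol‑2‑one (racemic, diastereomers) | CC1=CC2(C#CCO[Si](C)(C)C(C)(C)C)OC(=O)OC2CC1 | intermediate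
7 | methyl 2‑{[(tert‑butyldimethylsilyl)oxy]methyl}‑3‑(6‑hydroxy‑3‑methylcyclohex‑2‑en‑1‑ylidene)prop‑2‑enoate (racemic, diastereomers) | COC(=O)C(CO[Si](C)(C)C(C)(C)C)=C=C1C=C(C)CCC1O | intermediate
8 | 10‑hydroxy‑4‑iodo‑7‑methyl‑3‑{[(tert‑butyldimethylsilyl)oxy]methyl}‑1‑oxaspiro[4.5]deca‑3,6‑dien‑2‑one (racemic, diastereomers) | CC1=CC2(OC(=O)C(CO[Si](C)(C)C(C)(C)C)=C2I)C(O)CC1 | intermediate
9 | 4‑iodo‑7‑methyl‑3‑{[(tert‑butyldimethylsilyl)oxy]methyl}‑1‑oxaspiro[4.5]deca‑3,6‑diene‑2,10‑dione (racemic) | CC1=CC2(OC(=O)C(CO[Si](C)(C)C(C)(C)C)=C2I)C(=O)CC1 | intermediate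
10 | 7‑methyl‑2,10‑dioxo‑3‑{[(tert‑butyldimethylsilyl)oxy]methyl}‑1‑oxaspiro[4.5]deca‑3,6‑diene‑4‑carbaldehyde (racemic) | CC1=CC2(OC(=O)C(CO[Si](C)(C)C(C)(C)C)=C2C=O)C(=O)CC1 | intermediate
11 | 2,3‑dibromoprop‑1‑ene | C=C(Br)CBr | starting material
12 | trimethylsilyl ether of 13 (both spiro epimers) | CC1=CC2(OC(=O)C(CO[Si](C)(C)C(C)(C)C)=C2[C@@H](O[Si](C)(C)C)CC(Br)=C)C(=O)CC1 | intermediate
13 | 4‑[(1S)‑3‑bromo‑1‑hydroxybut‑3‑en‑1‑yl]‑7‑methyl‑3‑{[(tert‑butyldimethylsilyl)oxy]methyl}‑1‑oxaspiro[4.5]deca‑3,6‑diene‑2,10‑dione (both spiro epimers) | CC1=CC2(OC(=O)C(CO[Si](C)(C)C(C)(C)C)=C2[C@@H](O)CC(Br)=C)C(=O)CC1 | intermediate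
14 | (1S)‑3‑bromo‑1‑[7‑methyl‑2,10‑dioxo‑3‑{[(tert‑butyldimethylsilyl)oxy]methyl}‑1‑oxaspiro[4.5]deca‑3,6‑dien‑4‑yl]but‑3‑en‑1‑yl acetate (both spiro epimers) | CC1=CC2(OC(=O)C(CO[Si](C)(C)C(C)(C)C)=C2[C@@H](OC(C)=O)CC(Br)=C)C(=O)CC1 | intermediate
15 | (8S)‑8‑acetoxy‑1‑hydroxy‑13‑(tert‑butyldimethylsilyloxy)‑1,6‑cyclogermacra‑4,7(11),10(14)‑trien‑6,12‑olide (extra C1–C6 bond; ring A = C1–C6, ring B = C1, C10, C9, C8, C7, C6; mixture at C1/C6) | CC1=CC23OC(=O)C(CO[Si](C)(C)C(C)(C)C)=C2[C@@H](OC(C)=O)CC(=C)C3(O)CC1 | intermediate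
16 | potassium alkoxide of 15 | CC1=CC23OC(=O)C(CO[Si](C)(C)C(C)(C)C)=C2[C@@H](OC(C)=O)CC(=C)C3([O-])CC1.[K+] | intermediate
17 | potassium (4Z,8S)‑8‑acetoxy‑13‑(tert‑butyldimethylsilyloxy)‑1‑oxo‑6,12‑epoxygermacra‑4,6,10(14),11‑tetraen‑12‑olate (furanolate) | C=C1C[C@H](OC(C)=O)c2c(CO[Si](C)(C)C(C)(C)C)c([O-])oc2/C=C(/C)CCC1=O.[K+] | intermediate
18 | (4Z,8S)‑8‑acetoxy‑12,13‑bis(tert‑butyldimethylsilyloxy)‑6,12‑epoxygermacra‑4,6,10(14),11‑tetraen‑1‑one (2‑silyloxyfuran fused at C6–C7 to the ten‑membered ring) | C=C1C[C@H](OC(C)=O)c2c(CO[Si](C)(C)C(C)(C)C)c(O[Si](C)(C)C(C)(C)C)oc2/C=C(/C)CCC1=O | intermediate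
19 | (1R,4Z,8S)‑8‑acetoxy‑12,13‑bis(tert‑butyldimethylsilyloxy)‑6,12‑epoxygermacra‑4,6,10(14),11‑tetraen‑1‑ol | C=C1C[C@H](OC(C)=O)c2c(CO[Si](C)(C)C(C)(C)C)c(O[Si](C)(C)C(C)(C)C)oc2/C=C(/C)CC[C@H]1O | intermediate
20 | (1R,4Z,6R,8S)‑8‑acetoxy‑1,13‑dihydroxygermacra‑4,7(11),10(14)‑trien‑6,12‑olide | C=C1C[C@H](OC(C)=O)C2=C(CO)C(=O)O[C@@H]2/C=C(/C)CC[C@H]1O | intermediate
21 | 8α,13‑diacetoxy‑1β‑hydroxygermacra‑4,7(11),10(14)‑trien‑6α,12‑olide (1R,4Z,6R,8S) | C=C1C[C@H](OC(C)=O)C2=C(COC(C)=O)C(=O)O[C@@H]2/C=C(/C)CC[C@H]1O | target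

## Step count and risks

Total steps: 13. Longest linear sequence: 12 (steps 1 and 3–13, from 1 to 21); step 2 is a one‑step side branch.

Three steps most likely to fail:

**Step 11 (proposed new ring expansion).** The alkoxide may be silylated before it fragments, or the furanolate may add to the new enone before it is silylated. The fallback uses known chemistry and sets out from 15, returning at 20. The alkoxy radical is generated under Suárez hypoiodite conditions (PhI(OAc)2, I2, visible light, CH2Cl2); β‑scission of C1–C6 gives the captodative C6 radical, which is trapped by iodine and acetate as the ring‑expanded (4Z,8S)‑6,8‑diacetoxy‑13‑(tert‑butyldimethylsilyloxy)‑1‑oxogermacra‑4,7(11),10(14)‑trien‑6,12‑olide F4. Zinc in acetic acid removes the γ‑acetoxy group to give enone butenolide F5. (S)‑Me‑CBS/catecholborane reduction followed by Et3N equilibration at C6 gives the 13‑silyl ether F6, and HF·pyridine returns 20.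

**Step 4 (carbonylation of a carbonate that is both allylic and propargylic).** Palladium may ionise through the π‑allyl manifold, or the acylpalladium may insert the ring olefin. The fallback sets out from 5 and returns at 10. Aqueous quench of 5 gives the free 1‑{3‑[(tert‑butyldimethylsilyl)oxy]prop‑1‑yn‑1‑yl}‑3‑methylcyclohex‑2‑ene‑1,6‑diol F1. Alkoxide‑directed anti‑carbomagnesiation (ClMgCH2SiMe2(OiPr), CuI cat., THF), then CO2 and acid, gives the spiro butenolide 10‑hydroxy‑4‑{[isopropoxy(dimethyl)silyl]methyl}‑7‑methyl‑3‑{[(tert‑butyldimethylsilyl)oxy]methyl}‑1‑oxaspiro[4.5]deca‑3,6‑dien‑2‑one F2. Tamao oxidation (KF, KHCO3, H2O2) gives the 4‑(hydroxymethyl) diol F3, and Swern oxidation of both hydroxyls gives 10.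

**Step 12 (C6 configuration).** The preference for 6R under amine equilibration is an expectation, not a demonstrated fact; the reagent‑controlled reduction at C1 is the lesser concern. The fallback sets out from 19 and returns at 20. Compound 19 is isolated after a buffered, fluoride‑free work‑up of the reduction, then protonated at −78 °C in toluene with a Lewis‑acid‑assisted chiral Brønsted acid (BINOL·SnCl4, enantiomer chosen by trial). This sets C6 kinetically under reagent control. HF·pyridine in the same flask removes the remaining silyl ether to give 20 (no new compound: F0).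

## Further compounds

F1 | step 4 | 1‑{3‑[(tert‑butyldimethylsilyl)oxy]prop‑1‑yn‑1‑yl}‑3‑methylcyclohex‑2‑ene‑1,6‑diol | CC1=CC(O)(C#CCO[Si](C)(C)C(C)(C)C)C(O)CC1
F2 | step 4 | 10‑hydroxy‑4‑{[isopropoxy(dimethyl)silyl]methyl}‑7‑methyl‑3‑{[(tert‑butyldimethylsilyl)oxy]methyl}‑1‑oxaspiro[4.5]deca‑3,6‑dien‑2‑one | CC1=CC2(OC(=O)C(CO[Si](C)(C)C(C)(C)C)=C2C[Si](C)(C)OC(C)C)C(O)CC1
F3 | step 4 | 10‑hydroxy‑4‑(hydroxymethyl)‑7‑methyl‑3‑{[(tert‑butyldimethylsilyl)oxy]methyl}‑1‑oxaspiro[4.5]deca‑3,6‑dien‑2‑one | CC1=CC2(OC(=O)C(CO[Si](C)(C)C(C)(C)C)=C2CO)C(O)CC1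
F4 | step 11 | (4Z,8S)‑6,8‑diacetoxy‑13‑(tert‑butyldimethylsilyloxy)‑1‑oxogermacra‑4,7(11),10(14)‑trien‑6,12‑olide | C=C1C[C@H](OC(C)=O)C2=C(CO[Si](C)(C)C(C)(C)C)C(=O)OC2(OC(C)=O)/C=C(/C)CCC1=O
F5 | step 11 | (4Z,8S)‑8‑acetoxy‑13‑(tert‑butyldimethylsilyloxy)‑1‑oxogermacra‑4,7(11),10(14)‑trien‑6,12‑olide (C6 epimers) | C=C1C[C@H](OC(C)=O)C2=C(CO[Si](C)(C)C(C)(C)C)C(=O)OC2/C=C(/C)CCC1=O
F6 | step 11 | (1R,4Z,6R,8S)‑8‑acetoxy‑1‑hydroxy‑13‑(tert‑butyldimethylsilyloxy)germacra‑4,7(11),10(14)‑trien‑6,12‑olide | C=C1C[C@H](OC(C)=O)C2=C(CO[Si](C)(C)C(C)(C)C)C(=O)O[C@@H]2/C=C(/C)CC[C@H]1O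
F0 | step 12 | none | none
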